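Ines, you want a quick number for the south-east run and you suspect that product chokes the reaction. Subtract before you believe that.

| setting | south-west | north-east | south | north | south-east |
|---|---|---|---|---|---|
| starting material | 0.800 M | 0.400 M | 0.800 M | 0.800 M | 0.800 M |
| partner | 0.880 M | 0.480 M | 1.30 M | 0.880 M | 0.880 M |
| product |  |  |  | 0.400 M |  |
| time |  |  |  |  | 32 min |

| run | time / min | [product] / M |
|---|---|---|
| south-west run | 2.2 | 0.175 |
| south-west run | 4.3 | 0.271 |
| south-west run | 6.5 | 0.348 |
| south-west run | 8.7 | 0.406 |
| south-west run | 11 | 0.441 |
| south-west run | 13 | 0.481 |
| north-east run | 2.2 | 0.057 |
| north-east run | 4.3 | 0.107 |
| north-east run | 6.5 | 0.137 |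
| north-east run | 8.7 | 0.160 |
| north-east run | 11 | 0.192 |
| north-east run | 13 | 0.204 |
| south run | 2.2 | 0.220 |
| south run | 4.3 | 0.338 |
| south run | 6.5 | 0.432 |
| south run | 8.7 | 0.493 |
| south run | 11 | 0.545 |
| south run | 13 | 0.584 |
| north run | 2.2 | 0.566 |
| north run | 4.3 | 0.667 |
| north run | 6.5 | 0.752 |
| north run | 8.7 | 0.813 |
| north run | 11 | 0.861 |
| north run | 13 | 0.879 |

(scatter of a reading: 0.006 M)

- Overall: starting material + partner -> product.
- Constant volume, constant temperature.
- The analysis sees a species whether free or bound.
- "The second partner" is partner.
- An order is taken over about fifteen percent of the charge, up and down.

1. the power of [partner] that the first rate follows, about the charge of the south-west run; measure it at two percent of starting material made into product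
2. the power of [starting material] that the first rate follows, about the charge of the south-west run; measure it at two percent of starting material made into product (one fixed amount of product, the same in the runs compared)
3. the north-east run starts with 0.400 M less of starting material and of partner than the south-west run, and with no product. Compared where both hold the same amount of starting material, once fifteen percent of what the north-east run was charged with has turned into product, is the north-east run faster, slower or alike (within a tenth)?
4. product in the south-east run at 32 min, as a share of the starting material charged

Take the north run at 6.5 min. Minus the 0.400 M it was charged with, it has made 0.352 M, about the same as the 0.348 M of the south-west run. So drop the choke.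

Now use the pair the charges hand you, a same-excess comparison. Once the south-west run has used 0.400 M of starting material, it holds the north-east charge on paper, since both runs carry an excess of 0.0800 M partner. Divide each rate by the starting material and partner that the equation leaves, and call the result the paper constant. Around 2.2 min the north-east run goes at 0.0249 M min⁻¹, which gives 0.172 L mol⁻¹ min⁻¹. Around 11 min the south-west run goes at 0.0174 M min⁻¹, which gives 0.111 L mol⁻¹ min⁻¹, lower than the north-east value. The two moments lie 8.80 min apart. Call the logarithm of the ratio of paper constants, per minute of age between two flasks of equal excess, the fade: 0.0498 min⁻¹.

Answer the north-east question with faster, by a factor of about 1.55. Then carry the fade past the last south-west reading, since the south-east run has the same charge. On paper, ln((starting material + excess)/starting material) climbs by the excess times the summed paper constant. Starting from 13 min, that reaches 0.322 at 32 min. Expect 73.7%.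

The forecast, made from these runs, puts the partner order at 0.7, the starting-material order at 1, the north-east run faster and the share at 74%, between 68% and 79%, in the words “something decays with time or turnover”.

The simulation gives 0.92 for the partner order, 0.70 for the starting-material order, faster for the north-east run and 75.6% for the share.

    starting material + partner → product (0.2820 L mol⁻¹ min⁻¹)
    starting material + 2 partner → product + partner (0.1056 L² mol⁻² min⁻¹)
    2 partner → lost reagent (0.06420 L mol⁻¹ min⁻¹)
    starting material + partner ⇌ idle substrate-reagent adduct, settled at all times (1.170 L mol⁻¹)

In the south-west run the two product steps and the pairwise loss of partner to lost reagent ran side by side from the start, with part of both reactants held as idle substrate-reagent adduct, and over 8.80 min the fade of 0.0498 min⁻¹ makes a factor of 1.55 beside the simulated ratio of 1.5. In the south-east run the pairwise loss of partner went on past 13 min, and at 32 min product stood at 75.6% of the starting material charged.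

All runs are calculated on assumed constants.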